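**Retrosynthetic overview**
1. Last step: the pyran ring is opened at O9–C3' (C–O) and C8–C2'. This gives a chiral ortho-quinone methide (from an 8-hydroxy-cacalol) and the left-half 3-methylbenzofuran-7-ol. One dehydrative oxa-[4+2] closes the pyran, dearomatises the left furan and sets C8, C2' and C3'.
2. Right half: furan ring by O-alkylation with chloroacetone and cyclodehydration on a 7,8-dihydroxy-1-tetralone. The tetralone comes from Friedel–Crafts closure of an (S)-4-arylpentanoic acid (C5 set by asymmetric hydrogenation), made from 3,4-dimethoxytoluene and succinic anhydride.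
3. Left half: furan ring first (creosol + chloroacetone), then ortho-formylation, Wittig methylenation and hydroboration/B-alkyl Suzuki coupling for the (E)-pentenyl chain.
4. Ring order: carbocycle, right furan; left furan; pyran and dihydrofuran together in the last step.
5. Locants: cacalol numbering (O1 … C9a) for the right half, primed benzofuran numbering for the left half.

Assumption: the catalyst antipode written in step 3 is taken to be the one that gives the (S)-acid; the mirror-image catalyst is used if experiment shows the opposite sense. In step 15 the catalyst antipode that gives the matched cycloaddition is to be established by experiment.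

**Route**

Step 1
Reactants: 1 3,4-dimethoxytoluene; 2 succinic anhydride
Product: 3 4-(4,5-dimethoxy-2-methylphenyl)-4-oxobutanoic acid
Conditions: AlCl3 (2.2 equiv), CH2Cl2/PhNO2, 0 °C to rt; aq. HCl
Reagents that add atoms: none
Why: Friedel–Crafts (Haworth) acylation goes to the ring position para to one methoxy group and ortho to the methyl group, the only unhindered activated site.

Step 2
Reactants: 3
Product: 4 4-(4,5-dimethoxy-2-methylphenyl)pent-4-enoic acid
Conditions: Ph3PCH3Br, KOtBu (3 equiv each), THF, 0 °C to reflux; aq. HCl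
Reagents that add atoms: methyltriphenylphosphonium bromide, C[P+](c1ccccc1)(c1ccccc1)c1ccccc1.[Br-]
Why: Wittig methylenation of the aryl ketone; the carboxylate formed by the first equivalent of base is inert to the ylide.

Step 3
Reactants: 4
Product: 5 (S)-4-(4,5-dimethoxy-2-methylphenyl)pentanoic acid
Conditions: H2 (6 atm), [Ir(cod)((Sa,S)-SIPHOX)][B(3,5-(CF3)2C6H3)4] (1 mol%), Et3N (0.5 equiv), MeOH, rt
Reagents that add atoms: none
Why: carboxy-directed iridium-catalysed asymmetric hydrogenation of the 1,1-disubstituted alkene sets the benzylic methyl stereocentre (S, the later C5) under catalyst control.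

Step 4
Reactants: 5
Product: 6 (S)-7,8-dimethoxy-4,5-dimethyl-3,4-dihydronaphthalen-1(2H)-one
Conditions: P2O5/MeSO3H (Eaton's reagent), rt
Reagents that add atoms: none
Why: intramolecular Friedel–Crafts acylation closes onto the only free position ortho to the side chain, and the remote stereocentre is not enolisable.

Step 5
Reactants: 6
Product: 7 (S)-7,8-dihydroxy-4,5-dimethyl-3,4-dihydronaphthalen-1(2H)-one
Conditions: BBr3 (3 equiv), CH2Cl2, −78 °C to rt; H2O
Reagents that add atoms: none
Why: Lewis-acid cleavage of both aryl methyl ethers with BBr3, which leaves the ketone and the stereocentre untouched.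

Step 6
Reactants: 7; 8 chloroacetone
Product: 9 (S)-8-hydroxy-4,5-dimethyl-7-(2-oxopropoxy)-3,4-dihydronaphthalen-1(2H)-one
Conditions: K2CO3 (1.2 equiv), KI (10 mol%), acetone, 50 °C
Reagents that add atoms: none
Why: Williamson etherification is selective for the 7-OH because the 8-OH is locked in a hydrogen bond to the peri carbonyl group.

Step 7
Reactants: 9
Product: 10 (S)-9-hydroxy-3,4,5-trimethyl-6,7-dihydronaphtho[2,3-b]furan-8(5H)-one
Conditions: polyphosphoric acid, 85 °C
Reagents that add atoms: none
Why: acid-mediated cyclodehydration of the aryloxyacetone (intramolecular Friedel–Crafts hydroxyalkylation, then loss of water) at the only free aromatic position builds the 3-methylfuran ring.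

Step 8
Reactants: 10
Product: 11 (5S)-3,4,5-trimethyl-5,6,7,8-tetrahydronaphtho[2,3-b]furan-8,9-diol (mixture of C8 epimers)
Conditions: NaBH4 (2 equiv), THF/MeOH, 0 °C; pH 7 buffer; used crude
Reagents that add atoms: none
Why: borohydride reduction of the aryl ketone gives the ortho-hydroxybenzyl alcohol; the C8 configuration is irrelevant because C8 becomes planar in the next step.

Step 9
Reactants: 12 2-methoxy-4-methylphenol (creosol); 8 chloroacetone
Product: 13 1-(2-methoxy-4-methylphenoxy)propan-2-one
Conditions: K2CO3, KI (10 mol%), acetone, reflux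
Reagents that add atoms: none
Why: Williamson etherification of the single phenol.

Step 10
Reactants: 13
Product: 14 7-methoxy-3,5-dimethylbenzofuran
Conditions: polyphosphoric acid, toluene, 90 °C
Reagents that add atoms: none
Why: cyclodehydration of the aryloxyacetone onto the one free position ortho to the ether oxygen gives the 3-methylbenzofuran.

Step 11
Reactants: 14
Product: 15 3,5-dimethylbenzofuran-7-ol
Conditions: BBr3 (1.5 equiv), CH2Cl2, −78 to 0 °C; H2O
Reagents that add atoms: none
Why: BBr3 cleavage of the aryl methyl ether, which the benzofuran tolerates at low temperature.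

Step 12
Reactants: 15
Product: 16 7-hydroxy-3,5-dimethylbenzofuran-6-carbaldehyde
Conditions: MgCl2, Et3N, (CH2O)n, MeCN, reflux; aq. HCl
Reagents that add atoms: paraformaldehyde (as formaldehyde), C=O
Why: Casnati–Skattebøl ortho-formylation, in which the magnesium phenoxide delivers formaldehyde only to the free ortho position C6.

Step 13
Reactants: 16
Product: 17 3,5-dimethyl-6-vinylbenzofuran-7-ol
Conditions: Ph3PCH3Br, KOtBu (2.5 equiv each), THF, 0 °C to rt
Reagents that add atoms: methyltriphenylphosphonium bromide, C[P+](c1ccccc1)(c1ccccc1)c1ccccc1.[Br-]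
Why: Wittig methylenation of the salicylaldehyde with excess ylide to allow for the phenoxide.

Step 14
Reactants: 17; 18 (E)-1-bromoprop-1-ene
Product: 20 3,5-dimethyl-6-[(E)-pent-3-en-1-yl]benzofuran-7-ol, via alkylborane 19 (not isolated)
Conditions: 9-BBN (2.3 equiv), THF, 0 °C to rt; then 18, PdCl2(dppf) (5 mol%), aq. K3PO4, DMF, 50 °C
Reagents that add atoms: none
Why: anti-Markovnikov hydroboration of the styrene followed by B-alkyl Suzuki–Miyaura coupling, which transfers the alkenyl bromide with retention of its E geometry.

Step 15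
Reactants: 11; 20
Product: 22 target CNP0281983.1, via ortho-quinone methide 21 (not isolated)
Conditions: TRIP (10 mol%, the enantiomer matched to the drawn configuration of 22), 4 Å MS, PhCF3, −20 °C; 11 added slowly to 20 (1.5 equiv); Et3N quench
Reagents that add atoms: none
Why: Proposed new method: the chiral phosphoric acid dehydrates 11 to the hydrogen-bonded ortho-quinone methide 21 and binds the 7'-OH of 20 through its phosphoryl oxygen, so that C2' adds endo to C8 on the face that leaves H-8 pseudoaxial and anti to the pseudoaxial 5-CH3, and the phenol oxygen then closes onto the tertiary benzylic C3' cation (O9–C3' bond) before proton loss, which sets C8 (R), C2' (R) and C3' (R) with the cis ring fusion fixed by suprafacial addition across C2'=C3'; the closest known reaction type is the chiral-phosphoric-acid-catalysed oxa-[4+2] cycloaddition of ortho-quinone methides from ortho-hydroxybenzyl alcohols with styrenes, vinylindoles or enamides, not yet shown for a benzofuran 2π partner, a non-stabilised cyclic ortho-quinone methide or a substrate that already carries a stereocentre.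

**Compound list**

1 | 3,4-dimethoxytoluene | COc1ccc(C)cc1OC | starting material
2 | succinic anhydride | O=C1CCC(=O)O1 | starting material
3 | 4-(4,5-dimethoxy-2-methylphenyl)-4-oxobutanoic acid | OC(=O)CCC(=O)c1cc(OC)c(OC)cc1C | intermediate
4 | 4-(4,5-dimethoxy-2-methylphenyl)pent-4-enoic acid | OC(=O)CCC(=C)c1cc(OC)c(OC)cc1C | intermediate
5 | (S)-4-(4,5-dimethoxy-2-methylphenyl)pentanoic acid | OC(=O)CC[C@H](C)c1cc(OC)c(OC)cc1C | intermediate
6 | (S)-7,8-dimethoxy-4,5-dimethyl-3,4-dihydronaphthalen-1(2H)-one | O=C1CC[C@H](C)c2c(C)cc(OC)c(OC)c12 | intermediate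
7 | (S)-7,8-dihydroxy-4,5-dimethyl-3,4-dihydronaphthalen-1(2H)-one | O=C1CC[C@H](C)c2c(C)cc(O)c(O)c12 | intermediate
8 | chloroacetone | CC(=O)CCl | starting material
9 | (S)-8-hydroxy-4,5-dimethyl-7-(2-oxopropoxy)-3,4-dihydronaphthalen-1(2H)-one | O=C1CC[C@H](C)c2c(C)cc(OCC(C)=O)c(O)c12 | intermediate
10 | (S)-9-hydroxy-3,4,5-trimethyl-6,7-dihydronaphtho[2,3-b]furan-8(5H)-one | Cc1coc2c(O)c3C(=O)CC[C@H](C)c3c(C)c12 | intermediate
11 | (5S)-3,4,5-trimethyl-5,6,7,8-tetrahydronaphtho[2,3-b]furan-8,9-diol, C8 epimers | Cc1coc2c(O)c3C(O)CC[C@H](C)c3c(C)c12 | intermediate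
12 | 2-methoxy-4-methylphenol (creosol) | COc1cc(C)ccc1O | starting material
13 | 1-(2-methoxy-4-methylphenoxy)propan-2-one | COc1cc(C)ccc1OCC(C)=O | intermediate
14 | 7-methoxy-3,5-dimethylbenzofuran | COc1cc(C)cc2c(C)coc12 | intermediate
15 | 3,5-dimethylbenzofuran-7-ol | Oc1cc(C)cc2c(C)coc12 | intermediate
16 | 7-hydroxy-3,5-dimethylbenzofuran-6-carbaldehyde | O=Cc1c(C)cc2c(C)coc2c1O | intermediate
17 | 3,5-dimethyl-6-vinylbenzofuran-7-ol | C=Cc1c(C)cc2c(C)coc2c1O | intermediate
18 | (E)-1-bromoprop-1-ene | C/C=C/Br | starting material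
19 | 9-[2-(7-(9-borabicyclo[3.3.1]nonan-9-yloxy)-3,5-dimethylbenzofuran-6-yl)ethyl]-9-borabicyclo[3.3.1]nonane (not isolated) | Cc1coc2c(OB3C4CCCC3CCC4)c(CCB3C4CCCC3CCC4)c(C)cc12 | intermediate
20 | 3,5-dimethyl-6-[(E)-pent-3-en-1-yl]benzofuran-7-ol | C/C=C/CCc1c(C)cc2c(C)coc2c1O | intermediate
21 | (5S)-3,4,5-trimethyl-6,7-dihydronaphtho[2,3-b]furan-9(5H)-one, ortho-quinone methide with C8=C8a and C9=O (not isolated) | CC1=COC2=C1C(C)=C1[C@@H](C)CCC=C1C2=O | intermediate
22 | CNP0281983.1: (5S,8R)-3,4,5-trimethyl-5,6,7,8-tetrahydronaphtho[2,3-b]furan unit whose O9 and C8 are bonded to C3' and C2' of a (2'R,3'R)-7'-hydroxy-3',5'-dimethyl-6'-[(E)-pent-3-enyl]-2',3'-dihydrobenzofuran unit; cis-fused pyran; H-8, H-2' and 3'-CH3 on one face | C/C=C/CCc1c(C)cc2c(c1O)O[C@@H]1[C@@H]3CC[C@H](C)c4c3c(c3occ(C)c3c4C)O[C@]21C | target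

**Step count and risks**

Total steps: 15. Longest linear sequence: 9 (steps 1 to 8, then step 15).

Step 15 (proposed new step). Risks: rearomatisation to the 2-alkylated benzofuran instead of ring closure, exo or wrong-face addition, trapping of 21 by the furan of unreacted 11, and acid-promoted ionisation of the product ether. The fallback uses known chemistry and sets out from 11 (with 20). Condense 11 with phenylboronic acid (toluene, Dean–Stark) to the cyclic phenylboronate of 11 (a 2-phenyl-4H-1,3,2-dioxaborin) F1. Heat F1 with 20 in toluene at 150 °C in a sealed tube. Acid-free thermolysis releases 21, which undergoes a concerted, substrate-controlled thermal oxa-Diels–Alder reaction. The diastereomers are separated by HPLC, and the sequence comes back to the route at 22.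

Step 7. Risk: the ring-closure site is para to the tetralone carbonyl and flanked by a methyl group, so cyclodehydration may be slow or low-yielding. The fallback sets out from 6 and builds the furan by a Heck reaction instead of a Friedel–Crafts closure. Iodinate the single free aromatic position (NIS, cat. TFA, MeCN) to give (S)-6-iodo-7,8-dimethoxy-4,5-dimethyl-3,4-dihydronaphthalen-1(2H)-one F2. Demethylate with BBr3 to (S)-7,8-dihydroxy-6-iodo-4,5-dimethyl-3,4-dihydronaphthalen-1(2H)-one F3. Allylate the non-chelated 7-OH (allyl bromide, K2CO3, acetone) to (S)-7-(allyloxy)-8-hydroxy-6-iodo-4,5-dimethyl-3,4-dihydronaphthalen-1(2H)-one F4. Close by 5-exo intramolecular Heck reaction with isomerisation of the exocyclic alkene into the ring (Pd(OAc)2, Na2CO3, HCO2Na, n-Bu4NCl, DMF, 80 °C). The sequence comes back to the route at 10.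

Step 3. Risk: the ortho-methyl group on the aryl ring may erode rate or enantioselectivity. The fallback sets out from 1 and replaces steps 1 to 3 by alkylation and resolution. AlCl3-mediated Friedel–Crafts alkylation of 1 with γ-valerolactone gives racemic 4-(4,5-dimethoxy-2-methylphenyl)pentanoic acid F5. Classical resolution by recrystallisation of the 1-phenylethylammonium (S)-4-(4,5-dimethoxy-2-methylphenyl)pentanoate salt F6 (the amine enantiomer that crystallises with the (S)-acid being chosen by trial), then aq. HCl, comes back to the route at 5.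

**Further compounds**

F1 | step 15 | cyclic phenylboronate of 11 (2-phenyl-4H-1,3,2-dioxaborin bridging O8 and O9) | Cc1coc2c3OB(c4ccccc4)OC4CC[C@H](C)c(c34)c(C)c12
F2 | step 7 | (S)-6-iodo-7,8-dimethoxy-4,5-dimethyl-3,4-dihydronaphthalen-1(2H)-one | O=C1CC[C@H](C)c2c(C)c(I)c(OC)c(OC)c12
F3 | step 7 | (S)-7,8-dihydroxy-6-iodo-4,5-dimethyl-3,4-dihydronaphthalen-1(2H)-one | O=C1CC[C@H](C)c2c(C)c(I)c(O)c(O)c12
F4 | step 7 | (S)-7-(allyloxy)-8-hydroxy-6-iodo-4,5-dimethyl-3,4-dihydronaphthalen-1(2H)-one | O=C1CC[C@H](C)c2c(C)c(I)c(OCC=C)c(O)c12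
F5 | step 3 | racemic 4-(4,5-dimethoxy-2-methylphenyl)pentanoic acid | OC(=O)CCC(C)c1cc(OC)c(OC)cc1C
F6 | step 3 | 1-phenylethylammonium (S)-4-(4,5-dimethoxy-2-methylphenyl)pentanoate (one amine enantiomer, its stereochemistry not shown) | CC([NH3+])c1ccccc1.[O-]C(=O)CC[C@H](C)c1cc(OC)c(OC)cc1C
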